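Labdane numbering is used throughout: ring A is C1–C5/C10, ring B is C5–C10, C11–C12 link C9 to C13=C14–C15, C16 is the acetoxymethyl carbon on C13, C17 is the carboxyl carbon on C8, and C20 is the methyl on C10.

## The problem

The target is an ent-labdane, (5R,8S,9R,10S,13E)-16-acetoxylabda-6,13-diene-15,17-dioic acid. It is a trans-fused decalin whose ring B carries four contiguous stereocentres (C5, quaternary C10, C9 with the side chain, C8 with a carboxyl) and a C6=C7 alkene. The side chain ends in an (E)-trisubstituted enoic acid with an acetoxymethyl branch. The ring problem is to join C9 to a quaternary C10 with absolute control and then to close one ring so that the C5 hydrogen lies opposite C20. C10 can control the rest: its axial methyl and the axial C4 methyl shield one face of C5, and an axial substituent on C8 would be 1,3-diaxial to C20, so C8 can be left to equilibrium whenever a carbonyl sits beside it. Only the C9/C10 pair needs an external source of chirality. The fragile parts are the C8 acid (allylic and α to a carbonyl, so base can epimerise it or move the alkene into conjugation), the allylic acetate (lost to hydroxide, ionised by zerovalent palladium), and the need to distinguish two carboxylic acids from an acetate at the end. The feature that makes the key step possible is that C5 is bonded to two fully substituted carbons, C4 and C10. An exocyclic C5=C6 methylene can then be attacked only at C6, and the tertiary C5 radical cannot undergo the methyl shift that a cation would. An acyl radical at C7 leaves a ketone where it is needed to settle C8 and to place the C6=C7 alkene.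

## Retrosynthesis

**End game, 32 back to 27.** No skeletal bond is cut; the C17 oxidation level, the O-acetyl bond and the C15 ester are taken back. The C8 acid 32 is made last from primary alcohol 30, because the β,γ-unsaturated acid and aldehyde 31 are the most base-sensitive functions. Acetate 29 is formed from hydroxy acid 28 only after methyl ester 27 has been saponified, so no ester is ever cleaved beside the acetate. The C17 silyl ether survives hydroxide and leaves with fluoride. An acid-labile C15 ester would give a gentler last step but needs a longer fragment synthesis. The forward reaction must oxidise 30 without enolising aldehyde 31.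

**C12–C13, 27 back to 23 and 25.** Cutting between the sp3 C12 and the sp2 C13 gives a vinyl group on C9 (23) and the four-carbon iodoenoate 25. The alternative of forming C13=C14 by olefination of a ketone would give E/Z mixtures. Here the geometry is fixed in 25 by anti hydroiodination of ynoate 24 and carried through the coupling with retention. The forward step needs hydroboration of the vinyl group only, and coupling without exposing an allylic acetate to palladium, which is why C16 is a free alcohol at that stage.

**C6=C7 alkene, 23 back to ketone 20.** The alkene is traced to a C7 ketone through tosylhydrazone 21. A ketone at C7 serves two purposes: C8 can be equilibrated to the equatorial epimer, and the hydrazone dianion forms at the C6 methylene, not at the C8 methine, so the alkene is placed regioselectively. Dehydration of a C7 alcohol would not distinguish C6 from C8. C17 must stay at the alcohol oxidation level here, since a β-keto ester would not undergo this chemistry.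

**C6–C7, ketone 20 back to selenoester 18 (key disconnection).** Opening ring B between C6 and C7 gives a monocyclic acyl radical precursor with a C5 exocyclic methylene. This cut is preferred over C5–C6 or C9–C10 ring closures because it creates the C5 hydrogen under control of C10 and delivers the C7 carbonyl at once. A cationic version of the same bond formation would invite a methyl shift at C5. The precursor 18 has only two stereocentres that matter (C9, C10), and C8 may be either epimer. The forward step needs 6-endo closure faster than loss of CO, and hydrogen transfer to C5 from the face opposite C20.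

**Functional-group adjustments, 18 back to 9.** Selenoester 18 comes from acid 16 and diphenyl diselenide 17. Acid 16 comes from mono-silyl ether 14, diol 13 and acetonide 12 by differentiating the two hydroxymethyl arms on C8. That differentiation creates C8 without control, which is acceptable because C8 is equilibrated later. The vinyl group of 12 is traced through aldehyde 11 and alcohol 10 to acid 9. Installing the vinyl group before ring closure, not as a protected alcohol, removes a protection, a deprotection and the need for orthogonal ethers. The forward sequence must methylenate 11 without epimerising C9.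

**C9–C10, acid 9 back to ester 6, then 3 and 5.** The bond between the tertiary C9 and the quaternary C10 is cut as an Ireland–Claisen rearrangement of the β-cyclogeranyl ester 6. This cut makes both stereocentres, the quaternary carbon and the exocyclic methylene in one step from two achiral pieces. The symmetric acetonide in acid 3 keeps C8 prochiral, so 9 is a single compound. Ester 6 comes from acid 3 (by oxidation of alcohol 1) and β-cyclogeraniol 5 (by reduction of β-cyclocitral 4). The forward rearrangement needs the E(O) enolate in a chair, plus a chiral controller on the enolate oxygen for the absolute sense.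

## Roads not taken

**Alternative 1:** Both rings are cut at C4–C5 and C9–C10, back to acyclic geranylgeranyl diphosphate A1. In the forward direction ent-copalyl diphosphate synthase protonates the terminal alkene and the folded chain closes twice to ent-copalyl diphosphate A2. This is much better than the chosen plan at building the bicycle: two rings and the C5, C9 and C10 stereocentres form in one step as a single enantiomer, without protecting groups. Its weakness is what follows. A2 has an exocyclic C8=C17 alkene, an unoxidised C16 methyl and nothing at C6 or C7. The target would then need selective allylic oxidation of C16 beside several other allylic positions, conversion of the C8 methylene into an equatorial carboxyl, and a C6=C7 alkene at a position with no neighbouring handle. Enzyme and substrate supply also limit scale. The chosen plan takes about twelve steps to reach the decalin, but every oxidised carbon is placed by construction and the C7 carbonyl fixes both C8 and the alkene.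

**Alternative 2:** Ring A is cut at C1–C10, back to phenol A3, a para-cresol carrying a (Z)-alkenyl iodide tether. In the forward step zerovalent palladium inserts into the C–I bond and the phenolate para carbon attacks, giving dienone A4 with C10 quaternary. Its merits are real: C10 could be set catalytically with a chiral ligand, where the chosen plan uses a stoichiometric boron controller, and A4 already carries oxygen at C7. The weak points are that A4 has only one stereocentre. C5, C8 and C9 are all sp2 and would have to be set by successive reductions of a cross-conjugated dienone; C17 must still be attached at C8, the α-carbon of an enone; and the ring A alkene must be removed selectively. The tetrasubstituted arene A3 is itself a multi-step target. The chosen plan sets C9 together with C10 and leaves only C5 and C8, both under control of C10.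

**Alternative 3:** The side chain is cut at C12–C13 and C14–C15. Bromide A5 is turned into a C12 copper reagent, which adds syn across alkyne A6, and the alkenylcopper is trapped with CO2 to give acid A7. The merits are a three-component assembly with the alkene geometry fixed by syn addition, and a free C15 acid, which would save the saponification step of the chosen route. For the side chain alone it is as direct as the coupling of 23 with 25. Its weak point is that it does not address the ring system: A5 already contains all four ring stereocentres and the C6=C7 alkene, and it lies two steps beyond compound 23. It also makes a stoichiometric organometallic from the most valuable intermediate and needs a tert-butyl ether to acetate exchange at the end. The chosen route uses 23 directly, with catalytic palladium and a one-step partner.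

Key step: step 12

Assumptions:
- The (S,S)-bromoborane is written in step 4; the sense of induction is assigned by analogy, and if it delivers the mirror-image acid the (R,R)-reagent is used with no other change.
- Alcohol 1 is taken as a purchasable building block; it is otherwise two routine steps (ester reduction, acetonide formation) from triethyl ethane-1,1,2-tricarboxylate.

## Route

Step 1
Reactants: 1 2-(2,2-dimethyl-1,3-dioxan-5-yl)ethan-1-ol
Product: 3 2-(2,2-dimethyl-1,3-dioxan-5-yl)acetic acid, via dioxanyl acetaldehyde 2 (not isolated)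
Conditions: TEMPO (cat.), NaOCl (cat.), NaClO2, MeCN/phosphate buffer pH 6.7, 35 °C
Reagents that add atoms: sodium chlorite, [Na+].[O-]Cl=O
Why: Oxoammonium/chlorite oxidation of a primary alcohol to the acid through aldehyde 2; the near-neutral buffer spares the acid-labile 1,3-dioxane acetonide.

Step 2
Reactants: 4 β-cyclocitral (2,6,6-trimethylcyclohex-1-ene-1-carbaldehyde)
Product: 5 β-cyclogeraniol ((2,6,6-trimethylcyclohex-1-en-1-yl)methanol)
Conditions: NaBH4, MeOH, 0 °C
Reagents that add atoms: none
Why: Borohydride 1,2-reduction of the hindered conjugated aldehyde; the tetrasubstituted alkene is not touched.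

Step 3
Reactants: 3 2-(2,2-dimethyl-1,3-dioxan-5-yl)acetic acid; 5 β-cyclogeraniol
Product: 6 (2,6,6-trimethylcyclohex-1-en-1-yl)methyl 2-(2,2-dimethyl-1,3-dioxan-5-yl)acetate
Conditions: DCC, DMAP (cat.), CH2Cl2, 0 → 23 °C
Reagents that add atoms: none
Why: Steglich esterification of a primary allylic alcohol under neutral conditions, which keep the acetonide and do not ionise the allylic C–O bond.

Step 4
Reactants: 6 (2,6,6-trimethylcyclohex-1-en-1-yl)methyl 2-(2,2-dimethyl-1,3-dioxan-5-yl)acetate
Product: 9 (2R)-2-(2,2-dimethyl-1,3-dioxan-5-yl)-2-[(1S)-1,3,3-trimethyl-2-methylidenecyclohexyl]acetic acid, via boron ketene acetal 7 (not isolated), via acyloxyborane 8 (not isolated)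
Conditions: (4S,5S)-2-bromo-1,3-bis{[3,5-bis(trifluoromethyl)phenyl]sulfonyl}-4,5-diphenyl-1,3,2-diazaborolidine (1.5 equiv), Et3N, toluene/hexane, −78 °C, then 4 → 23 °C; aqueous work-up
Reagents that add atoms: none
Why: Enantioselective Ireland–Claisen rearrangement through a chiral boron ketene acetal: Et3N in toluene–hexane should favour the E(O) enolate 7 (dioxanyl group cis to the allyloxy oxygen), whose chair transition state places that group and the C20 methyl axial and so gives the C9/C10 relative configuration of the target. The C2-symmetric bis-sulfonamide on boron shields one enolate face and sets the absolute configuration of both new centres (9R,10S) together; the symmetric acetonide keeps C8 prochiral, so 9 is one compound.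

Step 5
Reactants: 9 (2R)-2-(2,2-dimethyl-1,3-dioxan-5-yl)-2-[(1S)-1,3,3-trimethyl-2-methylidenecyclohexyl]acetic acid
Product: 10 (2R)-2-(2,2-dimethyl-1,3-dioxan-5-yl)-2-[(1S)-1,3,3-trimethyl-2-methylidenecyclohexyl]ethan-1-ol
Conditions: LiAlH4, THF, 0 °C → reflux
Reagents that add atoms: none
Why: Hydride reduction of the hindered carboxylic acid to the primary alcohol; acetonide and alkenes are inert and C9 cannot epimerise at this oxidation level.

Step 6
Reactants: 10 (2R)-2-(2,2-dimethyl-1,3-dioxan-5-yl)-2-[(1S)-1,3,3-trimethyl-2-methylidenecyclohexyl]ethan-1-ol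
Product: 11 (2R)-2-(2,2-dimethyl-1,3-dioxan-5-yl)-2-[(1S)-1,3,3-trimethyl-2-methylidenecyclohexyl]acetaldehyde
Conditions: Dess–Martin periodinane, pyridine, CH2Cl2, 0 → 23 °C
Reagents that add atoms: none
Why: Dess–Martin oxidation under buffered, non-basic conditions should give the α-branched aldehyde without epimerising C9.

Step 7
Reactants: 11 (2R)-2-(2,2-dimethyl-1,3-dioxan-5-yl)-2-[(1S)-1,3,3-trimethyl-2-methylidenecyclohexyl]acetaldehyde
Product: 12 2,2-dimethyl-5-{(1R)-1-[(1S)-1,3,3-trimethyl-2-methylidenecyclohexyl]prop-2-en-1-yl}-1,3-dioxane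
Conditions: Ph3PCH3Br, KN(SiMe3)2, THF, −78 → 0 °C
Reagents that add atoms: methyltriphenylphosphonium bromide, C[P+](c1ccccc1)(c1ccccc1)c1ccccc1.[Br-]
Why: Wittig methylenation at low temperature; addition of the ylide to the aldehyde should be faster than removal of the hindered C9 hydrogen, so C9 is kept.

Step 8
Reactants: 12 2,2-dimethyl-5-{(1R)-1-[(1S)-1,3,3-trimethyl-2-methylidenecyclohexyl]prop-2-en-1-yl}-1,3-dioxane
Product: 13 2-{(1R)-1-[(1S)-1,3,3-trimethyl-2-methylidenecyclohexyl]prop-2-en-1-yl}propane-1,3-diol
Conditions: PPTS, MeOH, 23 °C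
Reagents that add atoms: none
Why: Acid-catalysed transacetalisation to methanol removes the acetonide; the unactivated alkenes are not protonated by this weak acid.

Step 9
Reactants: 13 2-{(1R)-1-[(1S)-1,3,3-trimethyl-2-methylidenecyclohexyl]prop-2-en-1-yl}propane-1,3-diol
Product: 14 3-{[tert-butyl(dimethyl)silyl]oxy}-2-{(1R)-1-[(1S)-1,3,3-trimethyl-2-methylidenecyclohexyl]prop-2-en-1-yl}propan-1-ol (both C2 epimers; C2 is labdane C8)
Conditions: NaH (1.0 equiv), THF, 0 °C; then TBSCl (1.0 equiv), 0 → 23 °C
Reagents that add atoms: tert-butyl(chloro)dimethylsilane, CC(C)(C)[Si](C)(C)Cl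
Why: Monosilylation of a symmetrical 1,3-diol through its sparingly soluble monosodium alkoxide limits bis-silylation. The two arms are diastereotopic, so both C8 epimers form; this is harmless because C8 is equilibrated after ring closure.

Step 10
Reactants: 14 3-{[tert-butyl(dimethyl)silyl]oxy}-2-{(1R)-1-[(1S)-1,3,3-trimethyl-2-methylidenecyclohexyl]prop-2-en-1-yl}propan-1-ol (both C2 epimers)
Product: 16 (3R)-2-({[tert-butyl(dimethyl)silyl]oxy}methyl)-3-[(1S)-1,3,3-trimethyl-2-methylidenecyclohexyl]pent-4-enoic acid (both C2 epimers), via seco aldehyde 15 (not isolated)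
Conditions: TEMPO (cat.), PhI(OAc)2, MeCN/H2O, 23 °C
Reagents that add atoms: water, O
Why: Oxoammonium oxidation takes the primary alcohol through aldehyde 15 and its hydrate to the acid; no chlorine-based oxidant is present, so the two alkenes and the silyl ether are left alone.

Step 11
Reactants: 16 (3R)-2-({[tert-butyl(dimethyl)silyl]oxy}methyl)-3-[(1S)-1,3,3-trimethyl-2-methylidenecyclohexyl]pent-4-enoic acid (both C2 epimers); 17 diphenyl diselenide
Product: 18 Se-phenyl (3R)-2-({[tert-butyl(dimethyl)silyl]oxy}methyl)-3-[(1S)-1,3,3-trimethyl-2-methylidenecyclohexyl]pent-4-eneselenoate (both C2 epimers)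
Conditions: Bu3P, CH2Cl2, 23 °C
Reagents that add atoms: none
Why: Phosphine-mediated selenoesterification: Bu3P and the diselenide activate the carboxylate as an acyloxyphosphonium ion, which phenylselenolate attacks at the acyl carbon under neutral conditions.

Step 12
Reactants: 18 Se-phenyl (3R)-2-({[tert-butyl(dimethyl)silyl]oxy}methyl)-3-[(1S)-1,3,3-trimethyl-2-methylidenecyclohexyl]pent-4-eneselenoate (both C2 epimers)
Product: 20 (3S,4R,4aS,8aR)-3-({[tert-butyl(dimethyl)silyl]oxy}methyl)-4-ethenyl-4a,8,8-trimethyl-3,4,4a,5,6,7,8,8a-octahydronaphthalen-2(1H)-one, via C8-epimeric ketones 19 (not isolated)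
Conditions: (Me3Si)3SiH (1.5 equiv, slow addition), AIBN (0.2 equiv), PhH (0.01 M), 80 °C; then DBU (0.5 equiv), 23 °C
Reagents that add atoms: none
Why: The silyl radical takes PhSe from 18 and the C7 acyl radical adds to C6, the terminal carbon of the C5 methylene, closing ring B by a 6-endo-trig path; the closest known reaction type is the stannane- or silane-mediated acyl radical cyclisation of phenyl selenoesters onto 1,1-disubstituted alkenes. The 5-exo mode would need bond formation at C5, which is fully substituted and flanked by the quaternary C4 and C10, so the substrate secures the regioselectivity. The tertiary C5 radical cannot undergo the methyl shift open to a cation and is reduced by (Me3Si)3SiH on the face opposite the axial C20 and C4 methyl groups, which creates the C5 stereocentre and the trans ring fusion under control of C10. Ring closure must outrun loss of CO and direct reduction of the secondary acyl radical; the quaternary C10 in the tether and slow addition of the silane favour it. The C9 vinyl group is a spectator because attack on it would be a 4-exo or 5-endo closure. Either C8 epimer cyclises, and DBU then equilibrates C8 beside the new ketone to the equatorial CH2OTBS epimer, since the axial epimer is 1,3-diaxial to C20.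

Step 13
Reactants: 20 (3S,4R,4aS,8aR)-3-({[tert-butyl(dimethyl)silyl]oxy}methyl)-4-ethenyl-4a,8,8-trimethyl-3,4,4a,5,6,7,8,8a-octahydronaphthalen-2(1H)-one
Product: 21 N'-[(2E,3R,4R,4aS,8aR)-3-({[tert-butyl(dimethyl)silyl]oxy}methyl)-4-ethenyl-4a,8,8-trimethyloctahydronaphthalen-2(1H)-ylidene]-4-methylbenzenesulfonohydrazide
Conditions: TsNHNH2, MeOH, 50 °C
Reagents that add atoms: 4-methylbenzenesulfonohydrazide, Cc1ccc(cc1)S(=O)(=O)NN
Why: Condensation of the ketone with tosylhydrazide; the hydrazone should form with N–N anti to the branched C8, and C8 stays in its equilibrium (equatorial) configuration, with its descriptor changing only through priority.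

Step 14
Reactants: 21 N'-[(2E,3R,4R,4aS,8aR)-3-({[tert-butyl(dimethyl)silyl]oxy}methyl)-4-ethenyl-4a,8,8-trimethyloctahydronaphthalen-2(1H)-ylidene]-4-methylbenzenesulfonohydrazide
Product: 23 tert-butyl{[(1R,2S,4aR,8aS)-1-ethenyl-5,5,8a-trimethyl-1,2,4a,5,6,7,8,8a-octahydronaphthalen-2-yl]methoxy}dimethylsilane, via C7 vinyllithium 22 (not isolated)
Conditions: LiN(iPr)2 (4 equiv), THF, −78 → 23 °C; then H2O
Reagents that add atoms: none
Why: Shapiro reaction: the second deprotonation occurs at the C6 methylene syn to the sulfonamide nitrogen, loss of sulfinate and N2 gives vinyllithium 22, and protonation gives the C6=C7 alkene. The C8 hydrogen is not removed, so C8 and C5 are unchanged.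

Step 15
Reactants: 24 methyl 4-hydroxybut-2-ynoate
Product: 25 methyl (2Z)-4-hydroxy-3-iodobut-2-enoate
Conditions: NaI, AcOH (3 equiv), MeCN, 80 °C
Reagents that add atoms: sodium iodide, [Na+].[I-]
Why: Anti hydroiodination of the ynoate (conjugate addition of iodide, protonation anti to iodine) gives the Z iodoenoate; its hydroxymethyl group is trans to the ester and cannot lactonise.

Step 16
Reactants: 23 tert-butyl{[(1R,2S,4aR,8aS)-1-ethenyl-5,5,8a-trimethyl-1,2,4a,5,6,7,8,8a-octahydronaphthalen-2-yl]methoxy}dimethylsilane; 25 methyl (2Z)-4-hydroxy-3-iodobut-2-enoate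
Product: 27 methyl (5R,8S,9R,10S,13E)-17-{[tert-butyl(dimethyl)silyl]oxy}-16-hydroxylabda-6,13-dien-15-oate, via B-alkyl-9-BBN 26 (not isolated)
Conditions: 9-BBN, THF, 23 → 50 °C; then 25, PdCl2(dppf) (5 mol %), AsPh3, Cs2CO3, DMF/H2O, 23 °C
Reagents that add atoms: none
Why: Hydroboration–Suzuki–Miyaura coupling: 9-BBN adds only to the monosubstituted vinyl group (boron on C12) and leaves the cis-disubstituted ring alkene, and the alkyl group is transferred to the alkenylpalladium iodide with retention, so C12 ends cis to the ester (13E). C16 is kept as the free alcohol so that no allylic acetate meets zerovalent palladium.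

Step 17
Reactants: 27 methyl (5R,8S,9R,10S,13E)-17-{[tert-butyl(dimethyl)silyl]oxy}-16-hydroxylabda-6,13-dien-15-oate
Product: 28 (5R,8S,9R,10S,13E)-17-{[tert-butyl(dimethyl)silyl]oxy}-16-hydroxylabda-6,13-dien-15-oic acid
Conditions: LiOH·H2O, THF/MeOH/H2O, 23 °C; then 1 M HCl to pH 3, 0 °C
Reagents that add atoms: lithium hydroxide, [Li+].[OH-]
Why: Saponification of the conjugated methyl ester before the acetate exists; no stereocentre is α to a carbonyl at this stage and the primary silyl ether resists hydroxide.

Step 18
Reactants: 28 (5R,8S,9R,10S,13E)-17-{[tert-butyl(dimethyl)silyl]oxy}-16-hydroxylabda-6,13-dien-15-oic acid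
Product: 29 (5R,8S,9R,10S,13E)-16-acetoxy-17-{[tert-butyl(dimethyl)silyl]oxy}labda-6,13-dien-15-oic acid
Conditions: Ac2O, pyridine, DMAP (cat.), CH2Cl2, 0 → 23 °C; then H2O/THF
Reagents that add atoms: acetic anhydride, CC(=O)OC(C)=O
Why: Acetylation of the primary allylic alcohol; the mixed anhydride formed at the C15 acid is hydrolysed in the aqueous quench.

Step 19
Reactants: 29 (5R,8S,9R,10S,13E)-16-acetoxy-17-{[tert-butyl(dimethyl)silyl]oxy}labda-6,13-dien-15-oic acid
Product: 30 (5R,8S,9R,10S,13E)-16-acetoxy-17-hydroxylabda-6,13-dien-15-oic acid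
Conditions: HF·pyridine, pyridine, THF, 0 → 23 °C
Reagents that add atoms: none
Why: Fluoride-mediated desilylation buffered with pyridine; the acetate, the enoic acid and both alkenes are stable to these conditions.

Step 20
Reactants: 30 (5R,8S,9R,10S,13E)-16-acetoxy-17-hydroxylabda-6,13-dien-15-oic acid
Product: 32 (5R,8S,9R,10S,13E)-16-acetoxylabda-6,13-diene-15,17-dioic acid, via C17 aldehyde 31 (not isolated)
Conditions: TEMPO (cat.), PhI(OAc)2, MeCN/H2O, 0 → 23 °C
Reagents that add atoms: water, O
Why: Oxoammonium oxidation of the primary alcohol to the acid in one flask; aldehyde 31 is hydrated and oxidised as it forms in a weakly acidic medium, which should limit enolisation toward C8 (epimerisation or shift of the alkene into conjugation), and the acetate and alkenes are inert.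

## Compound list

1 | 2-(2,2-dimethyl-1,3-dioxan-5-yl)ethan-1-ol | OCCC1COC(C)(C)OC1 | starting material
2 | 2-(2,2-dimethyl-1,3-dioxan-5-yl)acetaldehyde | O=CCC1COC(C)(C)OC1 | intermediate (not isolated)
3 | 2-(2,2-dimethyl-1,3-dioxan-5-yl)acetic acid | OC(=O)CC1COC(C)(C)OC1 | intermediate
4 | β-cyclocitral | CC1=C(C=O)C(C)(C)CCC1 | starting material
5 | β-cyclogeraniol | CC1=C(CO)C(C)(C)CCC1 | intermediate
6 | (2,6,6-trimethylcyclohex-1-en-1-yl)methyl 2-(2,2-dimethyl-1,3-dioxan-5-yl)acetate | CC1=C(COC(=O)CC2COC(C)(C)OC2)C(C)(C)CCC1 | intermediate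
7 | E(O) boron ketene acetal of 6 (O-boryl = (4S,5S)-1,3-bis{[3,5-bis(trifluoromethyl)phenyl]sulfonyl}-4,5-diphenyl-1,3,2-diazaborolidin-2-yl; dioxanyl group cis to the allyloxy oxygen) | CC1=C(CO/C(OB2N(S(=O)(=O)c3cc(C(F)(F)F)cc(C(F)(F)F)c3)[C@@H](c3ccccc3)[C@H](c3ccccc3)N2S(=O)(=O)c2cc(C(F)(F)F)cc(C(F)(F)F)c2)=C\C2COC(C)(C)OC2)C(C)(C)CCC1 | intermediate (not isolated)
8 | acyloxyborane of acid 9 (same diazaborolidinyl group on the carboxyl oxygen) | O=C(OB1N(S(=O)(=O)c2cc(C(F)(F)F)cc(C(F)(F)F)c2)[C@@H](c2ccccc2)[C@H](c2ccccc2)N1S(=O)(=O)c1cc(C(F)(F)F)cc(C(F)(F)F)c1)[C@H](C1COC(C)(C)OC1)[C@]1(C)CCCC(C)(C)C1=C | intermediate (not isolated)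
9 | (2R)-2-(2,2-dimethyl-1,3-dioxan-5-yl)-2-[(1S)-1,3,3-trimethyl-2-methylidenecyclohexyl]acetic acid | OC(=O)[C@H](C1COC(C)(C)OC1)[C@]1(C)CCCC(C)(C)C1=C | intermediate
10 | (2R)-2-(2,2-dimethyl-1,3-dioxan-5-yl)-2-[(1S)-1,3,3-trimethyl-2-methylidenecyclohexyl]ethan-1-ol | OC[C@H](C1COC(C)(C)OC1)[C@]1(C)CCCC(C)(C)C1=C | intermediate
11 | (2R)-2-(2,2-dimethyl-1,3-dioxan-5-yl)-2-[(1S)-1,3,3-trimethyl-2-methylidenecyclohexyl]acetaldehyde | O=C[C@H](C1COC(C)(C)OC1)[C@]1(C)CCCC(C)(C)C1=C | intermediate
12 | 2,2-dimethyl-5-{(1R)-1-[(1S)-1,3,3-trimethyl-2-methylidenecyclohexyl]prop-2-en-1-yl}-1,3-dioxane | C=C[C@H](C1COC(C)(C)OC1)[C@]1(C)CCCC(C)(C)C1=C | intermediate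
13 | 2-{(1R)-1-[(1S)-1,3,3-trimethyl-2-methylidenecyclohexyl]prop-2-en-1-yl}propane-1,3-diol | C=C[C@H](C(CO)CO)[C@]1(C)CCCC(C)(C)C1=C | intermediate
14 | 3-{[tert-butyl(dimethyl)silyl]oxy}-2-{(1R)-1-[(1S)-1,3,3-trimethyl-2-methylidenecyclohexyl]prop-2-en-1-yl}propan-1-ol, both C2 (labdane C8) epimers | C=C[C@H](C(CO)CO[Si](C)(C)C(C)(C)C)[C@]1(C)CCCC(C)(C)C1=C | intermediate
15 | (3R)-2-({[tert-butyl(dimethyl)silyl]oxy}methyl)-3-[(1S)-1,3,3-trimethyl-2-methylidenecyclohexyl]pent-4-enal, both C2 epimers | C=C[C@H](C(C=O)CO[Si](C)(C)C(C)(C)C)[C@]1(C)CCCC(C)(C)C1=C | intermediate (not isolated)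
16 | (3R)-2-({[tert-butyl(dimethyl)silyl]oxy}methyl)-3-[(1S)-1,3,3-trimethyl-2-methylidenecyclohexyl]pent-4-enoic acid, both C2 epimers | C=C[C@H](C(C(=O)O)CO[Si](C)(C)C(C)(C)C)[C@]1(C)CCCC(C)(C)C1=C | intermediate
17 | diphenyl diselenide | c1ccccc1[Se][Se]c1ccccc1 | starting material
18 | Se-phenyl (3R)-2-({[tert-butyl(dimethyl)silyl]oxy}methyl)-3-[(1S)-1,3,3-trimethyl-2-methylidenecyclohexyl]pent-4-eneselenoate, both C2 epimers | C=C[C@H](C(C(=O)[Se]c1ccccc1)CO[Si](C)(C)C(C)(C)C)[C@]1(C)CCCC(C)(C)C1=C | intermediate
19 | (4R,4aS,8aR)-3-({[tert-butyl(dimethyl)silyl]oxy}methyl)-4-ethenyl-4a,8,8-trimethyloctahydronaphthalen-2(1H)-one, both C3 (labdane C8) epimers | C=C[C@@H]1C(CO[Si](C)(C)C(C)(C)C)C(=O)C[C@@H]2C(C)(C)CCC[C@@]12C | intermediate (not isolated)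
20 | (3S,4R,4aS,8aR)-3-({[tert-butyl(dimethyl)silyl]oxy}methyl)-4-ethenyl-4a,8,8-trimethyl-3,4,4a,5,6,7,8,8a-octahydronaphthalen-2(1H)-one (labdane: 7-oxo, 5R,8S,9R,10S) | C=C[C@@H]1[C@@H](CO[Si](C)(C)C(C)(C)C)C(=O)C[C@@H]2C(C)(C)CCC[C@@]12C | intermediate
21 | N'-[(2E,3R,4R,4aS,8aR)-3-({[tert-butyl(dimethyl)silyl]oxy}methyl)-4-ethenyl-4a,8,8-trimethyloctahydronaphthalen-2(1H)-ylidene]-4-methylbenzenesulfonohydrazide | C=C[C@@H]1[C@@H](CO[Si](C)(C)C(C)(C)C)/C(=N/NS(=O)(=O)c3ccc(C)cc3)C[C@@H]2C(C)(C)CCC[C@@]12C | intermediate
22 | C7-lithio derivative of 23 (vinyllithium at labdane C7) | C=C[C@@H]1[C@@H](CO[Si](C)(C)C(C)(C)C)C([Li])=C[C@@H]2C(C)(C)CCC[C@@]12C | intermediate (not isolated)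
23 | tert-butyl{[(1R,2S,4aR,8aS)-1-ethenyl-5,5,8a-trimethyl-1,2,4a,5,6,7,8,8a-octahydronaphthalen-2-yl]methoxy}dimethylsilane | C=C[C@@H]1[C@@H](CO[Si](C)(C)C(C)(C)C)C=C[C@@H]2C(C)(C)CCC[C@@]12C | intermediate
24 | methyl 4-hydroxybut-2-ynoate | COC(=O)C#CCO | starting material
25 | methyl (2Z)-4-hydroxy-3-iodobut-2-enoate | COC(=O)/C=C(\I)CO | intermediate
26 | 9-[(5R,8S,9R,10S)-17-{[tert-butyl(dimethyl)silyl]oxy}-13,14,15,16-tetranorlabd-6-en-12-yl]-9-borabicyclo[3.3.1]nonane | C(C[C@@H]1[C@@H](CO[Si](C)(C)C(C)(C)C)C=C[C@@H]2C(C)(C)CCC[C@@]12C)B3C4CCCC3CCC4 | intermediate (not isolated)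
27 | methyl (5R,8S,9R,10S,13E)-17-{[tert-butyl(dimethyl)silyl]oxy}-16-hydroxylabda-6,13-dien-15-oate | OC/C(=C/C(=O)OC)CC[C@@H]1[C@@H](CO[Si](C)(C)C(C)(C)C)C=C[C@@H]2C(C)(C)CCC[C@@]12C | intermediate
28 | (5R,8S,9R,10S,13E)-17-{[tert-butyl(dimethyl)silyl]oxy}-16-hydroxylabda-6,13-dien-15-oic acid | OC/C(=C/C(=O)O)CC[C@@H]1[C@@H](CO[Si](C)(C)C(C)(C)C)C=C[C@@H]2C(C)(C)CCC[C@@]12C | intermediate
29 | (5R,8S,9R,10S,13E)-16-acetoxy-17-{[tert-butyl(dimethyl)silyl]oxy}labda-6,13-dien-15-oic acid | CC(=O)OC/C(=C/C(=O)O)CC[C@@H]1[C@@H](CO[Si](C)(C)C(C)(C)C)C=C[C@@H]2C(C)(C)CCC[C@@]12C | intermediate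
30 | (5R,8S,9R,10S,13E)-16-acetoxy-17-hydroxylabda-6,13-dien-15-oic acid | CC(=O)OC/C(=C/C(=O)O)CC[C@@H]1[C@@H](CO)C=C[C@@H]2C(C)(C)CCC[C@@]12C | intermediate
31 | (5R,8S,9R,10S,13E)-16-acetoxy-17-oxolabda-6,13-dien-15-oic acid | CC(=O)OC/C(=C/C(=O)O)CC[C@@H]1[C@@H](C=O)C=C[C@@H]2C(C)(C)CCC[C@@]12C | intermediate (not isolated)
32 | (5R,8S,9R,10S,13E)-16-acetoxylabda-6,13-diene-15,17-dioic acid | CC(=O)OC/C(=C/C(=O)O)CC[C@@H]1[C@@H](C(=O)O)C=C[C@@H]2C(C)(C)CCC[C@@]12C | target

## Step count and least certain steps

Total step count: 20. Longest linear sequence: 18 steps (from 1 through steps 1, 3–14 and 16–20); steps 2 and 15 make the two side fragments.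

**Step 12 (key step).** The hindered tertiary C5 radical is captured slowly by the bulky silane, so hydrogen transfer on the face next to C20 may compete and erode the trans ring fusion. To a lesser degree, loss of CO from the secondary acyl radical may compete with ring closure, which initiation at lower temperature would temper. Fallback: the ring-fusion hydrogen is set by enolate protonation instead of radical reduction. The ketone mixture from step 12 (20 with its cis-fused C5 epimer F1) is enolised kinetically at C6 with LiN(iPr)2 and silylated with Me3SiCl to the C6=C7 trimethylsilyl enol ether F2. Oxidation with Pd(OAc)2 in MeCN (Saegusa–Ito) gives the 5-en-7-one F3. Reduction with lithium in liquid NH3/THF with one equivalent of t-BuOH, quenched with NH4Cl, protonates C5 axially and returns the trans-fused ketone 20.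

**Step 4.** The allyl terminus is a tetrasubstituted ring alkene and the enolate substituent is branched, so the rearrangement may be slow, a boat pathway may erode the C9/C10 relationship, and face discrimination by the boron controller may be incomplete. The Lewis-acidic bromoborane may also open the acetonide. Fallback: ester 6 is enolised with LiN(iPr)2 in THF at −78 °C and silylated with Me3SiCl to the E(O) trimethylsilyl ketene acetal F4. This rearranges on warming to the racemic trimethylsilyl ester F5, which is hydrolysed in the work-up to 9 together with its enantiomer F6. Crystallisation with 1-phenylethylamine (whichever enantiomer gives the less soluble salt of 9) gives the 1-phenylethylammonium salt F7, and acidification returns 9.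

**Step 14 (with step 13).** Condensation of a β-silyloxy ketone with a hydrazide may be accompanied by loss of silanol and conjugate addition of the hydrazide, and the excess amide base may attack the sulfonyl arene. Fallback: the alkene is placed through the enolate instead of the hydrazone. Ketone 20 is deprotonated at C6 with LiN(iPr)2 at −78 °C and trapped with PhNTf2 as the C7 enol triflate F8. Reduction with Pd(OAc)2/PPh3, Bu3N and HCO2H in DMF at 60 °C returns diene 23.

**Step 16.** Hydroboration of a vinyl group attached to a tertiary carbon beside a quaternary centre may be slow, and transmetalation of the branched alkylborane may lose out to protodeboronation. Fallback: a Negishi coupling through the iodide. Diene 23 is hydroborated with 9-BBN and oxidised (NaOH, H2O2) to the C12 alcohol F9, which is converted with I2, PPh3 and imidazole into the C12 iodide F10. Zinc insertion (Zn, LiCl, THF) gives the alkylzinc iodide F11. This is coupled, with Pd(PPh3)4 as catalyst, with the tetrahydropyranyl ether F12 of iodoenoate 25 (from 25, dihydropyran, PPTS) to the tetrahydropyranyl ether F13 of the coupling product. PPTS in MeOH then returns 27.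

## Further compounds

F1 | step 12 | (3S,4R,4aS,8aS)-3-({[tert-butyl(dimethyl)silyl]oxy}methyl)-4-ethenyl-4a,8,8-trimethyloctahydronaphthalen-2(1H)-one (cis-fused C5 epimer of 20) | C=C[C@@H]1[C@@H](CO[Si](C)(C)C(C)(C)C)C(=O)C[C@H]2C(C)(C)CCC[C@@]12C
F2 | step 12 | C6=C7 trimethylsilyl enol ether of 20 and F1 (C5 epimers) | C=C[C@@H]1[C@@H](CO[Si](C)(C)C(C)(C)C)C(O[Si](C)(C)C)=CC2C(C)(C)CCC[C@@]12C
F3 | step 12 | (8S,9R,10S)-17-{[tert-butyl(dimethyl)silyl]oxy}-5-en-7-one corresponding to 20 | C=C[C@@H]1[C@@H](CO[Si](C)(C)C(C)(C)C)C(=O)C=C2C(C)(C)CCC[C@@]12C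
F4 | step 4 | E(O) trimethylsilyl ketene acetal of 6 (dioxanyl group cis to the allyloxy oxygen) | CC1=C(CO/C(O[Si](C)(C)C)=C\C2COC(C)(C)OC2)C(C)(C)CCC1
F5 | step 4 | trimethylsilyl ester of racemic 9 (one enantiomer drawn) | C[Si](C)(C)OC(=O)[C@H](C1COC(C)(C)OC1)[C@]1(C)CCCC(C)(C)C1=C
F6 | step 4 | (2S)-2-(2,2-dimethyl-1,3-dioxan-5-yl)-2-[(1R)-1,3,3-trimethyl-2-methylidenecyclohexyl]acetic acid (enantiomer of 9) | OC(=O)[C@@H](C1COC(C)(C)OC1)[C@@]1(C)CCCC(C)(C)C1=C
F7 | step 4 | 1-phenylethylammonium salt of 9 (one amine enantiomer, whose configuration the SMILES omits) | [O-]C(=O)[C@H](C1COC(C)(C)OC1)[C@]1(C)CCCC(C)(C)C1=C.CC([NH3+])c1ccccc1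
F8 | step 14 | C7 enol triflate of 20 (C6=C7) | C=C[C@@H]1[C@@H](CO[Si](C)(C)C(C)(C)C)C(OS(=O)(=O)C(F)(F)F)=C[C@@H]2C(C)(C)CCC[C@@]12C
F9 | step 16 | (5R,8S,9R,10S)-17-{[tert-butyl(dimethyl)silyl]oxy}-13,14,15,16-tetranorlabd-6-en-12-ol | OCC[C@@H]1[C@@H](CO[Si](C)(C)C(C)(C)C)C=C[C@@H]2C(C)(C)CCC[C@@]12C
F10 | step 16 | corresponding C12 iodide | ICC[C@@H]1[C@@H](CO[Si](C)(C)C(C)(C)C)C=C[C@@H]2C(C)(C)CCC[C@@]12C
F11 | step 16 | corresponding C12 alkylzinc iodide | I[Zn]CC[C@@H]1[C@@H](CO[Si](C)(C)C(C)(C)C)C=C[C@@H]2C(C)(C)CCC[C@@]12C
F12 | step 16 | methyl (2Z)-3-iodo-4-(oxan-2-yloxy)but-2-enoate | COC(=O)/C=C(\I)COC1CCCCO1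
F13 | step 16 | 16-O-(oxan-2-yl) ether of 27 | O(C/C(=C/C(=O)OC)CC[C@@H]1[C@@H](CO[Si](C)(C)C(C)(C)C)C=C[C@@H]2C(C)(C)CCC[C@@]12C)C3CCCCO3
A1 | alternative 1 | (E,E,E)-geranylgeranyl diphosphate | CC(C)=CCC/C(C)=C/CC/C(C)=C/CC/C(C)=C/COP(=O)(O)OP(=O)(O)O
A2 | alternative 1 | ent-copalyl diphosphate | O=P(O)(O)OP(=O)(O)OC/C=C(\C)CC[C@@H]1C(=C)CC[C@@H]2C(C)(C)CCC[C@@]12C
A3 | alternative 2 | 3-(2-{[tert-butyl(dimethyl)silyl]oxy}ethyl)-5-[(4Z)-5-iodo-2-methylpent-4-en-2-yl]-4-methylphenol | Cc1c(CCO[Si](C)(C)C(C)(C)C)cc(O)cc1C(C)(C)C/C=C\I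
A4 | alternative 2 | bicyclic cyclohexadienone | CC(C)(C)[Si](C)(C)OCCC1=CC(=O)C=C2C(C)(C)CC=C[C@@]12C
A5 | alternative 3 | C12 bromide of the silyl-protected decalin | BrCC[C@@H]1[C@@H](CO[Si](C)(C)C(C)(C)C)C=C[C@@H]2C(C)(C)CCC[C@@]12C
A6 | alternative 3 | 3-(tert-butoxy)prop-1-yne | C#CCOC(C)(C)C
A7 | alternative 3 | (E)-enoic acid with C16 tert-butyl ether | CC(C)(C)OC/C(=C/C(=O)O)CC[C@@H]1[C@@H](CO[Si](C)(C)C(C)(C)C)C=C[C@@H]2C(C)(C)CCC[C@@]12C
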